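(The numbers in the tables are simulated for substances that don't exist, noise included.)

The constant I had to know was how fast Lx shrinks in proportion to itself, and before reckoning it I asked which of the given numbers the outcome leaned on.

| flask | Lx | Xa | remark | time |
|---|---|---|---|---|
| red | 30 mM | 80 mM | run made earlier |  |
| teal | 40 mM | 80 mM | run made earlier |  |
| Wednesday's | 20 mM | 80.0 mM |  | 5.0 min |
| Sunday's | 20 mM | 120 mM |  | 5.0 min |

- red (time / s: Lx / %, Jy / %): 12.0: 95.9, 1.3; 25.0: 92.6, 2.6; 40.0: 86.8, 3.6; 50.0: 84.2, 5.0; 60.0: 80.3, 5.4
- teal (time / s: Lx / %, Jy / %): 10.0: 95.7, 0.5; 15.0: 94.4, 1.4; 30.0: 91.7, 2.9; 60.0: 81.1, 3.6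

(each reading ± 1 percentage point)

* part of the Lx that has reacted at the end, Wednesday's
* part of the Lx that has reacted at the end, Sunday's
* what raising the concentration of Xa from its lowest to its highest value here does to the part of the Lx that has reacted (changes below 5 percentage points count as none) (it falls / no change / it rises)

- what has gone from Lx into another species counts as reacted, even if it can come back

I read the constant from each last reading as the logarithm of charged over left, divided by the time. The charge of Lx seemed to matter little: the red run at 30 mM gave 0.219 min⁻¹ and the teal run at 40 mM gave 0.209 min⁻¹, and the two differ within the scatter. That scatter mattered modestly: one standard deviation on the red run's last reading moves its constant by 5.68%.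

Xa stood in excess, since Wednesday's Lx charge is a quarter of its Xa charge. The order in Xa stayed open: both runs used 80 mM, so neither shows it. I assumed first order, which makes the loss pseudo-first-order.

So I kept 0.0447 M⁻¹ s⁻¹, the mean constant per unit of c(Xa), and the part reacted is one minus the exponential of minus this number times c(Xa) times the time. That gave 65.8% for Wednesday's and 80.0% for Sunday's. The scatter above shifts Wednesday's figure by 2.1 percentage points, while the assumed order carries a gap of 14 points, which is larger.

The forecast said 62% (range 45% to 70%) and 75% (range 50% to 84%), with the trend as it rises. Its figures lie below mine, on the ground: “That step may be reversible, which could bring a plateau and lower the figure slightly”.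

The flask gave 69.4% for Wednesday's and 83.0% for Sunday's: it rises, by 14 points.

    Lx + Jy → Ul (k = 0.610 M⁻¹ s⁻¹)
    Lx + Xa → Jy + Rx (k = 0.0190 M⁻¹ s⁻¹)
    Lx + Xa + Rx → Jy + 2 Rx (k = 14.0 M⁻² s⁻¹)
    Lx + Rx ⇌ Dx, settled at all times (K = 15000 M⁻¹)

The difference in concentration of Xa was the main reason for the gap between the two flasks: Sunday's had 83.0% of its Lx reacted, and without that difference it had 69.4%. My 0.0447 M⁻¹ s⁻¹ had given 65.8% and 80.0%, each lower than the flask. For a further flask, like Wednesday's but with 20 mM of Xa, the same constant gives 23.5%. That flask had 25.6% of its Lx reacted, with 74.4% still free.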